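# Proposed total synthesis of CNP0269915.2: epicatechin 3-O-gallate-(4β→8)-epicatechin 3-O-gallate-(4β→8)-catechin

Flavan numbering is used for each unit (O1, C2, C3, C4, C4a, C5 to C8, C8a). Ring A is the benzo ring, ring C the pyran ring and ring B the catechol ring. "Top", "middle" and "bottom" follow the chain top C4 → middle C8, middle C4 → bottom C8. Bn = benzyl, TBS = tert-butyldimethylsilyl.

## Analysis of the target

The target is a linear B-type proanthocyanidin trimer. Three flavan-3-ol units, each a dioxygenated ring A fused to a dihydropyran ring C with a catechol ring B on C2, are joined by two C4–C8 bonds. The top and middle units are epicatechin units (2,3-cis) whose C4 substituent is trans to the C3 oxygen (4β), and both carry a galloyl ester on O3. The bottom unit is catechin (2,3-trans) with a free 3-hydroxyl. There are eight stereocentres: C2, C3 and C4 of the top unit, C2, C3 and C4 of the middle unit, and C2 and C3 of the bottom unit. The three groups are separated by aromatic rings, so each has to be controlled on its own. The molecule holds eighteen free phenols in air-sensitive catechol and pyrogallol rings, two aryl esters that cleave in base, C2 centres that epimerise in base once the ring B phenols are free, and two diarylmethine C4–C8 bonds that strong acid cleaves or scrambles. The difficulties are the regiochemistry (C8, not C6) and the 3,4-trans geometry of two interflavan bonds, the tendency of cationic flavan couplings to run on to oligomers, and the need to tell three secondary 3-oxygens apart (two acylated, one free). The strategy rests on ring C of the top unit. Its O1–C8a–C4a–C4 segment is a latent ortho-quinone methide, and its C2–C3 segment, with aryl on C2 cis to galloyloxy on C3, is a latent (Z)-enol gallate. C2, C3 and C4 of the top unit can therefore be made in one [4+2] addition on a middle–bottom dimer whose other five centres come from the chiral pool.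

## Retrosynthetic reasoning

**24 from 23.** All eighteen phenols and the bottom 3-hydroxyl are masked as benzyl ethers, so the last step cuts nineteen O–CH2Ph bonds at once. Benzyl ethers survive organolithium, Lewis acid, Brønsted acid and fluoride, and leave under neutral conditions that spare the esters and the C4–C8 bonds. The benzyl ether on the bottom O3 is what keeps that oxygen free of gallate.

**23 from 22 and 18, and 22 from 21.** The acyl C–O bond of the middle gallate is cut. This ester is made late because an aryl ester on the middle unit would not survive the aryllithium used to assemble the fragments. Until then a silyl ether holds the middle O3, distinct from the benzyl ethers and from the top gallate. The forward reactions are a fluoride desilylation and the acylation of a hindered secondary alcohol.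

**21 from 15 and 19, through 20.** The top O1–C2 and C3–C4 bonds are cut, which is the retron of a hetero-[4+2] addition of ortho-quinone methide 20 to enol ester 19. These two bonds are chosen because their removal leaves the top C4–middle C8 bond in place. The second interflavan bond, the one that in a cationic coupling invites C6 attack and chain growth, is then an ordinary aryl–CH(OH) bond in 15. The gain is ring C and three stereocentres in one step, with the top gallate delivered by 19. The forward reaction has to control regiochemistry (aryl at C2, acyloxy at C3), relative configuration (2,3-cis, 3,4-trans) and the face of 20.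

**19 from 17 and 18, and 17 from 16.** The vinyl C–O bond of the enol ester is cut, back to alkyne 17 and acid 18. The forward addition must be anti-Markovnikov and must give the Z double bond. Alkyne 17 comes from aldehyde 16 by a one-carbon homologation.

**15 from 14, and 14 from 9 and 12, through 13.** The bond between middle C8 and the carbinol carbon is cut, with middle C8 as the nucleophile (C–Br to C–Li) and an aldehyde as the electrophile. The phenol of the aldehyde has to be masked during the addition, because a free phenol would quench 13. An allyl ether is chosen since it can be removed under neutral conditions that the ionisable carbinol tolerates. Aldehyde 12 comes from 10 through 11 by two etherifications that exploit the chelated ortho-hydroxyl.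

**9 from 8 and 3.** The middle C4–bottom C8 bond is cut, the classical flavan-4-yl cation/arene disconnection. It is used only once in the route. The C8 bromine of 8 blocks self-condensation and is also the handle for the previous disconnection. The 3,4-trans geometry should follow from attack anti to the 3-silyloxy and 2-aryl groups.

**8 from 4 through 5, 6 and 7, and 3 from 1 through 2.** These are functional-group changes on the chiral-pool materials: benzylation, C8 bromination, silylation and C4 oxidation. C2 and C3 of the middle unit (from 4) and of the bottom unit (from 1) are never broken.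

## Alternatives that were turned down

**Alternative 1:** 
- **Disconnection:** the O1–C2 bonds of the middle and bottom units, cut together. This leads back to A2, in which both rings C are open, each C2 is a benzylic CH2 next to a free catechol, and both C8a oxygens are free phenols.
- **Forward key step:** anodic oxidation of the two catechols of A2. Each oxidised ring tautomerises to the quinone methide stage at C2, the C8a phenol adds, and both pyran rings close with return of the catechols, to give A1.
- **For it:** two rings form in one reagent-free operation, no chiral catalyst is needed, and two catechols never need protection.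
- **Against it:**
  - The two new C2 centres must come out with opposite relationships to C3 (cis in the middle unit, trans in the bottom unit). A kinetic closure onto a planar quinone methide has no element that would deliver the less stable 2,3-cis arrangement next to an O-galloyl C3 and a fully substituted C4.
  - The catechols of A1 are as easily oxidised as those of A2. The product is therefore exposed to re-oxidation at the electrode, which reopens C2 to epimerisation or leads to over-oxidation.
  - A2 needs the C3/C4 array of the middle unit built without the ring, so the C2 centres that 4 and 1 provide would be destroyed and made again.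
- **Comparison:** Alternative 1 is stronger in ring-forming economy and in protecting-group count. The chosen route makes only the three top centres and takes the other five from the chiral pool.

**Alternative 2:** 
- **Disconnection:** ring A of the middle unit, cut at C8–C8a and C6–C7 (and formally at C4a–C8a). This leads back to cyclobutenone A4, which carries the bottom unit and the open C2–C4 chain of the middle unit, and siloxyalkyne A5, which carries the complete top unit.
- **Forward key step:** on heating, A4 opens, adds A5 in a [2+2] sense, opens again and closes by 6π electrocyclisation to phenol A3, with the top unit fixed at C8 beside the free C8a hydroxyl.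
- **For it:** the position of the top unit on ring A is set by construction, no electrophilic substitution on a polyoxygenated arene is needed, and the three ring A oxygens come out differentiated.
- **Against it:**
  - A3 is still an open keto-phenol. Middle ring C must be closed afterwards with a 2,3-cis C2, by reduction and cyclisation next to an epimerisable α-silyloxy ketone centre.
  - A4 has to carry that same centre and a cyclobutenone methine through prolonged heating.
  - A5 requires a C4-alkynylated top unit to be turned into a sensitive siloxyalkyne.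
  - The C2–C4 chain of the middle unit does not come from 4.
  - After the annulation, ring closure, protecting-group exchange at C7 and two acylations remain, so the route is much longer.
- **Comparison:** Alternative 2 is stronger on one point, the unambiguous C8 regiochemistry. The chosen route secures the same point with the C8 bromine carried from 6 to 9 and needs no arene construction.

**Alternative 3:** 
- **Disconnection:** the C4–C4a bond of the middle unit. This leads back to carbinol A7, in which middle ring C is open, C2 is bound to ring A through an aryl ether, and the C4 carbinol carries the bottom unit.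
- **Forward key step:** acid ionises the C4 carbinol of A7, the neighbouring gallate shields one face, and C4a, the only free position ortho to the ether oxygen, closes ring C to give A6, which is identical with 23.
- **For it:** the key step is a well-understood cationic ring closure, intramolecular and regiochemically forced. The 3,4-trans relationship follows from ester participation. Both gallates are in place beforehand, so steps 15 and 16 of the chosen route would not be needed.
- **Against it:**
  - A7 contains a benzylic aryl ether at C2 on a 3,4-dibenzyloxyphenyl ring. The same acid can ionise it, with loss of the C2 configuration or of the ether.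
  - That ether has to be made by substitution at a secondary benzylic carbon with a phenol that already carries the whole top unit in its ortho position.
  - C2 and C3 of the middle unit are made afresh instead of being taken from 4.
- **Comparison:** Alternative 3 is stronger in the precedent of its key step and in the endgame. The chosen route offers a precursor reached from 4 and 1 by standard steps, with no acid-labile C2 ether and with the middle C2/C3 centres never at risk, at the price of a less proven ring-forming step.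

Key step: step 14

## Remarks on the chemistry (assumptions)

- Compounds 16 and 18 are taken as purchased.
- The acid of step 14 is used as a single antipode. Which antipode cooperates with the resident centres of 15 to give 21 cannot be told in advance, and the cooperating one is meant.
- The carbinol centre of 14 and 15 is formed without control and is removed in step 14.

## Route

Step 1
Reactants: 1 (+)-catechin
Product: 2 5,7,3',4'-tetra-O-benzyl-(+)-catechin
Conditions: BnBr (4.4 equiv), K2CO3, DMF, 0 °C to rt, argon
Reagents that add atoms: benzyl bromide, BrCc1ccccc1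
Why: Williamson etherification; K2CO3 deprotonates only the four phenols, so the secondary 3-hydroxyl stays free, and the mild base with exclusion of air should leave C2 and C3 untouched.

Step 2
Reactants: 2 5,7,3',4'-tetra-O-benzyl-(+)-catechin
Product: 3 3,5,7,3',4'-penta-O-benzyl-(+)-catechin
Conditions: NaH, BnBr, DMF, 0 °C to rt
Reagents that add atoms: benzyl bromide, BrCc1ccccc1
Why: Williamson etherification of the secondary alkoxide; with all phenols capped, base cannot open ring C, so both centres are kept, and the benzyl ether marks the bottom O3 as the one that is not acylated later.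

Step 3
Reactants: 4 (−)-epicatechin
Product: 5 5,7,3',4'-tetra-O-benzyl-(−)-epicatechin
Conditions: BnBr (4.4 equiv), K2CO3, DMF, 0 °C to rt, argon
Reagents that add atoms: benzyl bromide, BrCc1ccccc1
Why: Williamson etherification of the four phenols as in step 1; the axial 3-hydroxyl is not alkylated by carbonate, and C2 and C3 are retained.

Step 4
Reactants: 5 5,7,3',4'-tetra-O-benzyl-(−)-epicatechin
Product: 6 8-bromo-5,7,3',4'-tetra-O-benzyl-(−)-epicatechin
Conditions: NBS (1.0 equiv), CH2Cl2, −78 °C to rt
Reagents that add atoms: N-bromosuccinimide, O=C1CCC(=O)N1Br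
Why: Electrophilic aromatic bromination; C8 (ortho to O1 and to the 7-benzyloxy group, para to the 5-benzyloxy group) is favoured over C6, which lies between two benzyloxy groups, and one equivalent at low temperature should stop at the monobromide.

Step 5
Reactants: 6 8-bromo-5,7,3',4'-tetra-O-benzyl-(−)-epicatechin
Product: 7 8-bromo-3-O-TBS-5,7,3',4'-tetra-O-benzyl-(−)-epicatechin
Conditions: TBSCl, imidazole, DMF, rt
Reagents that add atoms: tert-butyldimethylsilyl chloride, CC(C)(C)[Si](C)(C)Cl
Why: Silylation of the only free hydroxyl; the silyl ether tolerates the organolithium and acid steps ahead and can later be removed in the presence of benzyl ethers and an aryl ester.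

Step 6
Reactants: 7 8-bromo-3-O-TBS-5,7,3',4'-tetra-O-benzyl-(−)-epicatechin
Product: 8 8-bromo-4β-(2-ethoxyethoxy)-3-O-TBS-5,7,3',4'-tetra-O-benzyl-(−)-epicatechin (4-alkoxy trans to the 3-silyloxy group)
Conditions: DDQ (2 equiv), 2-ethoxyethanol (5 equiv), CH2Cl2, rt
Reagents that add atoms: 2-ethoxyethanol, CCOCCO
Why: Benzylic oxidation by hydride abstraction; the C4 cation is stabilised by O1 and the 5- and 7-oxygens and is captured by the alcohol anti to the 3-silyloxy group, while benzyl ethers survive DDQ. The C4 configuration is of no consequence because this centre is ionised again in step 7.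

Step 7
Reactants: 8 8-bromo-4β-(2-ethoxyethoxy)-3-O-TBS-5,7,3',4'-tetra-O-benzyl-(−)-epicatechin; 3 3,5,7,3',4'-penta-O-benzyl-(+)-catechin
Product: 9 bromo dimer, 8-bromo-3-O-TBS-5,7,3',4'-tetra-O-benzylepicatechin-(4β→8)-3,5,7,3',4'-penta-O-benzylcatechin
Conditions: 3 (2 equiv), TMSOTf (0.2 equiv), CH2Cl2, −78 °C; Et3N quench
Reagents that add atoms: none
Why: Lewis-acid-mediated Friedel–Crafts alkylation of C8 of 3 by the flavan-4-yl cation from 8; attack anti to the 3-silyloxy and 2-aryl groups should set middle C4 trans to O3 (4β). The C8 bromine keeps 8 from alkylating itself, and the excess of 3 suppresses a second alkylation.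

Step 8
Reactants: 10 2,4,6-trihydroxybenzaldehyde
Product: 11 4,6-bis(benzyloxy)-2-hydroxybenzaldehyde
Conditions: BnBr (2.1 equiv), K2CO3, DMF, 0 °C to rt
Reagents that add atoms: benzyl bromide, BrCc1ccccc1
Why: Regioselective Williamson etherification; the para hydroxyl and one ortho hydroxyl are alkylated, and the remaining ortho hydroxyl is held in a hydrogen bond to the formyl group and reacts much more slowly.

Step 9
Reactants: 11 4,6-bis(benzyloxy)-2-hydroxybenzaldehyde
Product: 12 2-(allyloxy)-4,6-bis(benzyloxy)benzaldehyde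
Conditions: allyl bromide, K2CO3, DMF, 60 °C
Reagents that add atoms: allyl bromide, C=CCBr
Why: Williamson etherification of the chelated phenol under more forcing conditions; the allyl ether removes the acidic proton that would quench the aryllithium of step 10 and is orthogonal to benzyl and silyl ethers.

Step 10
Reactants: 9 bromo dimer; 12 2-(allyloxy)-4,6-bis(benzyloxy)benzaldehyde
Product: 14 allyl-protected carbinol, the dimer carrying CH(OH)[2-(allyloxy)-4,6-bis(benzyloxy)phenyl] at middle C8 (both carbinol epimers), via C8-lithio dimer 13 (not isolated)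
Conditions: n-BuLi (1.05 equiv), THF, −78 °C; then 12 (1.5 equiv), −78 to −30 °C; aq NH4Cl
Reagents that add atoms: none
Why: Bromine–lithium exchange on an aryl bromide flanked by two oxygens is fast at −78 °C and outruns benzylic deprotonation; the aryllithium then adds to the non-enolisable aldehyde (1,2-addition).

Step 11
Reactants: 14 allyl-protected carbinol
Product: 15 carbinol, the dimer carrying CH(OH)[2-hydroxy-4,6-bis(benzyloxy)phenyl] at middle C8 (both carbinol epimers)
Conditions: Pd(PPh3)4 (5 mol %), morpholine (10 equiv), THF, rt; filtration through Et3N-deactivated silica, used at once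
Reagents that add atoms: none
Why: Tsuji–Trost-type deallylation; zerovalent palladium ionises the aryl allyl ether and morpholine takes up the allyl group, under neutral to basic conditions that should not ionise the doubly benzylic carbinol and do not touch benzyl or silyl ethers.

Step 12
Reactants: 16 3,4-bis(benzyloxy)benzaldehyde
Product: 17 1,2-bis(benzyloxy)-4-ethynylbenzene
Conditions: dimethyl (1-diazo-2-oxopropyl)phosphonate, K2CO3, MeOH/THF, rt
Reagents that add atoms: dimethyl (1-diazo-2-oxopropyl)phosphonate, COP(=O)(OC)C(=[N+]=[N-])C(C)=O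
Why: Seyferth–Gilbert homologation in the Ohira–Bestmann form; the mild carbonate conditions suit an electron-rich, non-enolisable aryl aldehyde.

Step 13
Reactants: 17 1,2-bis(benzyloxy)-4-ethynylbenzene; 18 3,4,5-tris(benzyloxy)benzoic acid
Product: 19 (Z)-2-[3,4-bis(benzyloxy)phenyl]ethenyl 3,4,5-tris(benzyloxy)benzoate
Conditions: [RuCl2(p-cymene)]2 (1 mol %), P(4-ClC6H4)3 (3 mol %), DMAP (4 mol %), toluene, 60 °C
Reagents that add atoms: none
Why: Ruthenium-catalysed anti-Markovnikov addition of a carboxylic acid to a terminal alkyne; the alkyne is taken up as a ruthenium vinylidene, the carboxylate adds to its α-carbon, and protonolysis releases the enol ester with the Z geometry that this catalyst type is known to favour.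

Step 14
Reactants: 15 carbinol; 19 (Z)-2-[3,4-bis(benzyloxy)phenyl]ethenyl 3,4,5-tris(benzyloxy)benzoate
Product: 21 protected trimer, 5,7,3',4'-tetra-O-benzylepicatechin 3-O-(3,4,5-tri-O-benzylgallate)-(4β→8)-3-O-TBS-5,7,3',4'-tetra-O-benzylepicatechin-(4β→8)-3,5,7,3',4'-penta-O-benzylcatechin, via ortho-quinone methide 20 (not isolated)
Conditions: 3,3'-bis(2,4,6-triisopropylphenyl)-1,1'-binaphthyl-2,2'-diyl hydrogen phosphate (10 mol %, whichever antipode gives 21), 19 (3 equiv), 4 Å molecular sieves, toluene, −20 to 0 °C
Reagents that add atoms: none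
Why: Proposed new method: the chiral phosphoric acid should ionise the doubly benzylic carbinol of 15 to ortho-quinone methide 20 and stay hydrogen-bonded to its carbonyl oxygen; the oxygen-bearing alkene carbon of 19 (future C3, the β-carbon of the styrene) then attacks the methide carbon (future C4) while the quinone methide oxygen bonds to the benzylic carbon (future C2) in an asynchronous inverse-demand hetero-[4+2] addition. The closest known reaction type is the phosphoric-acid-catalysed [4+2] addition of ortho-quinone methides, made from ortho-hydroxybenzyl alcohols, to styrenes and enol ethers; a β-acyloxystyrene has not been shown as the 2π partner. Ring C of the top unit closes as a six-membered ring by this cycloaddition, which in its stepwise limit is a 6-exo-trig capture of the para-benzyloxybenzyl cation at C2 by the phenol oxygen. The step needs regioselectivity, and the 3,4-dibenzyloxyphenyl group should secure it, because its para oxygen stabilises positive charge at C2 far better than the acyloxy group could at C3. C2 is set cis to C3 by suprafacial addition across the Z double bond, which requires ring closure to outrun rotation about C2–C3. C3 is set trans to C4 by the approach that keeps the aryl and galloyloxy groups of 19 away from the quinone methide ring and from the doubly ortho-substituted middle ring A on C4 (exo to the E isomer of 20 or endo to its Z isomer, which give the same relative configuration). The absolute configuration at C4, and with it that of all three centres, is set by the face that the chiral phosphate leaves open, since the resident centres of the middle unit are too far from the methide carbon to be relied on. The molecular sieves take up the water formed, so that 20 does not return to 15.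

Step 15
Reactants: 21 protected trimer
Product: 22 desilylated trimer with free middle 3-hydroxyl, 5,7,3',4'-tetra-O-benzylepicatechin 3-O-(3,4,5-tri-O-benzylgallate)-(4β→8)-5,7,3',4'-tetra-O-benzylepicatechin-(4β→8)-3,5,7,3',4'-penta-O-benzylcatechin
Conditions: Bu4NF, AcOH, THF, 0 °C to rt
Reagents that add atoms: none
Why: Fluoride cleavage of the secondary silyl ether; buffering with acetic acid keeps the medium from attacking the top gallate ester, and benzyl ethers are inert.

Step 16
Reactants: 22 desilylated trimer; 18 3,4,5-tris(benzyloxy)benzoic acid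
Product: 23 nonadeca-O-benzyl target, carrying tri-O-benzylgallates on the top and middle O3
Conditions: 18 (3 equiv), DCC, DMAP, CH2Cl2, rt to 40 °C
Reagents that add atoms: none
Why: Steglich esterification; the middle 3-hydroxyl is the only free hydroxyl of 22, so no selectivity is required, and acylation at oxygen leaves C3 untouched.

Step 17
Reactants: 23 nonadeca-O-benzyl target
Product: 24 CNP0269915.2, epicatechin 3-O-gallate-(4β→8)-epicatechin 3-O-gallate-(4β→8)-catechin
Conditions: H2 (1 atm), Pd(OH)2/C, THF/MeOH/H2O, rt; filtration and freeze-drying under argon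
Reagents that add atoms: none
Why: Hydrogenolysis of nineteen benzyl ethers under neutral conditions; the aryl esters, the ring C ethers and the diarylmethine C4–C8 bonds should not be cleaved at atmospheric pressure, so all eight stereocentres are carried through.

## Compound list

1 | (+)-catechin, (2R,3S) | O[C@H]1Cc2c(O)cc(O)cc2O[C@@H]1c1ccc(O)c(O)c1 | starting material
2 | 5,7,3',4'-tetra-O-benzyl-(+)-catechin | O[C@H]1Cc2c(OCc9ccccc9)cc(OCc9ccccc9)cc2O[C@@H]1c1ccc(OCc9ccccc9)c(OCc9ccccc9)c1 | intermediate
3 | 3,5,7,3',4'-penta-O-benzyl-(+)-catechin | O(Cc9ccccc9)[C@H]1Cc2c(OCc9ccccc9)cc(OCc9ccccc9)cc2O[C@@H]1c1ccc(OCc9ccccc9)c(OCc9ccccc9)c1 | intermediate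
4 | (−)-epicatechin, (2R,3R) | O[C@@H]1Cc2c(O)cc(O)cc2O[C@@H]1c1ccc(O)c(O)c1 | starting material
5 | 5,7,3',4'-tetra-O-benzyl-(−)-epicatechin | O[C@@H]1Cc2c(OCc9ccccc9)cc(OCc9ccccc9)cc2O[C@@H]1c1ccc(OCc9ccccc9)c(OCc9ccccc9)c1 | intermediate
6 | 8-bromo-5,7,3',4'-tetra-O-benzyl-(−)-epicatechin | O[C@@H]1Cc2c(OCc9ccccc9)cc(OCc9ccccc9)c(Br)c2O[C@@H]1c1ccc(OCc9ccccc9)c(OCc9ccccc9)c1 | intermediate
7 | 8-bromo-3-O-TBS-5,7,3',4'-tetra-O-benzyl-(−)-epicatechin | CC(C)(C)[Si](C)(C)O[C@@H]1Cc2c(OCc9ccccc9)cc(OCc9ccccc9)c(Br)c2O[C@@H]1c1ccc(OCc9ccccc9)c(OCc9ccccc9)c1 | intermediate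
8 | 8-bromo-4β-(2-ethoxyethoxy)-3-O-TBS-5,7,3',4'-tetra-O-benzyl-(−)-epicatechin (3,4-trans) | CC(C)(C)[Si](C)(C)O[C@@H]1[C@@H](OCCOCC)c2c(OCc9ccccc9)cc(OCc9ccccc9)c(Br)c2O[C@@H]1c1ccc(OCc9ccccc9)c(OCc9ccccc9)c1 | intermediate
9 | bromo dimer, 8-bromo-3-O-TBS-5,7,3',4'-tetra-O-benzylepicatechin-(4β→8)-3,5,7,3',4'-penta-O-benzylcatechin | CC(C)(C)[Si](C)(C)O[C@@H]1[C@@H](c2c(OCc9ccccc9)cc(OCc9ccccc9)c3c2O[C@H](c2ccc(OCc9ccccc9)c(OCc9ccccc9)c2)[C@@H](OCc9ccccc9)C3)c2c(OCc9ccccc9)cc(OCc9ccccc9)c(Br)c2O[C@@H]1c1ccc(OCc9ccccc9)c(OCc9ccccc9)c1 | intermediate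
10 | 2,4,6-trihydroxybenzaldehyde | O=Cc1c(O)cc(O)cc1O | starting material
11 | 4,6-bis(benzyloxy)-2-hydroxybenzaldehyde | O=Cc1c(O)cc(OCc9ccccc9)cc1OCc9ccccc9 | intermediate
12 | 2-(allyloxy)-4,6-bis(benzyloxy)benzaldehyde | O=Cc1c(OCC=C)cc(OCc9ccccc9)cc1OCc9ccccc9 | intermediate
13 | C8-lithio dimer (9 with Li in place of Br) | CC(C)(C)[Si](C)(C)O[C@@H]1[C@@H](c2c(OCc9ccccc9)cc(OCc9ccccc9)c3c2O[C@H](c2ccc(OCc9ccccc9)c(OCc9ccccc9)c2)[C@@H](OCc9ccccc9)C3)c2c(OCc9ccccc9)cc(OCc9ccccc9)c([Li])c2O[C@@H]1c1ccc(OCc9ccccc9)c(OCc9ccccc9)c1 | intermediate (not isolated)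
14 | allyl-protected carbinol, dimer with CH(OH)[2-(allyloxy)-4,6-bis(benzyloxy)phenyl] at middle C8, both carbinol epimers | CC(C)(C)[Si](C)(C)O[C@@H]1[C@@H](c2c(OCc9ccccc9)cc(OCc9ccccc9)c3c2O[C@H](c2ccc(OCc9ccccc9)c(OCc9ccccc9)c2)[C@@H](OCc9ccccc9)C3)c2c(OCc9ccccc9)cc(OCc9ccccc9)c(C(O)c3c(OCc9ccccc9)cc(OCc9ccccc9)cc3OCC=C)c2O[C@@H]1c1ccc(OCc9ccccc9)c(OCc9ccccc9)c1 | intermediate
15 | carbinol, dimer with CH(OH)[2-hydroxy-4,6-bis(benzyloxy)phenyl] at middle C8, both carbinol epimers | CC(C)(C)[Si](C)(C)O[C@@H]1[C@@H](c2c(OCc9ccccc9)cc(OCc9ccccc9)c3c2O[C@H](c2ccc(OCc9ccccc9)c(OCc9ccccc9)c2)[C@@H](OCc9ccccc9)C3)c2c(OCc9ccccc9)cc(OCc9ccccc9)c(C(O)c3c(OCc9ccccc9)cc(OCc9ccccc9)cc3O)c2O[C@@H]1c1ccc(OCc9ccccc9)c(OCc9ccccc9)c1 | intermediate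
16 | 3,4-bis(benzyloxy)benzaldehyde | O=Cc1ccc(OCc9ccccc9)c(OCc9ccccc9)c1 | starting material
17 | 1,2-bis(benzyloxy)-4-ethynylbenzene | C#Cc1ccc(OCc9ccccc9)c(OCc9ccccc9)c1 | intermediate
18 | 3,4,5-tris(benzyloxy)benzoic acid | OC(=O)c1cc(OCc9ccccc9)c(OCc9ccccc9)c(OCc9ccccc9)c1 | starting material
19 | (Z)-2-[3,4-bis(benzyloxy)phenyl]ethenyl 3,4,5-tris(benzyloxy)benzoate | O=C(O/C=C\c1ccc(OCc9ccccc9)c(OCc9ccccc9)c1)c1cc(OCc9ccccc9)c(OCc9ccccc9)c(OCc9ccccc9)c1 | intermediate
20 | ortho-quinone methide from 15 (3,5-bis(benzyloxy)-6-methylidenecyclohexa-2,4-dienone with the dimer on the methylidene carbon; geometry of the exocyclic double bond not fixed) | CC(C)(C)[Si](C)(C)O[C@@H]1[C@@H](c2c(OCc9ccccc9)cc(OCc9ccccc9)c3c2O[C@H](c2ccc(OCc9ccccc9)c(OCc9ccccc9)c2)[C@@H](OCc9ccccc9)C3)c2c(OCc9ccccc9)cc(OCc9ccccc9)c(C=C3C(=O)C=C(OCc9ccccc9)C=C3OCc9ccccc9)c2O[C@@H]1c1ccc(OCc9ccccc9)c(OCc9ccccc9)c1 | intermediate (not isolated)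
21 | protected trimer, top 3-O-(tri-O-benzylgallate), middle 3-O-TBS, sixteen benzyl ethers; top and middle units 2,3-cis-3,4-trans, bottom unit 2,3-trans | CC(C)(C)[Si](C)(C)O[C@@H]1[C@@H](c2c(OCc9ccccc9)cc(OCc9ccccc9)c3c2O[C@H](c2ccc(OCc9ccccc9)c(OCc9ccccc9)c2)[C@@H](OCc9ccccc9)C3)c2c(OCc9ccccc9)cc(OCc9ccccc9)c([C@H]3c4c(OCc9ccccc9)cc(OCc9ccccc9)cc4O[C@H](c4ccc(OCc9ccccc9)c(OCc9ccccc9)c4)[C@@H]3OC(=O)c3cc(OCc9ccccc9)c(OCc9ccccc9)c(OCc9ccccc9)c3)c2O[C@@H]1c1ccc(OCc9ccccc9)c(OCc9ccccc9)c1 | intermediate
22 | desilylated trimer with free middle 3-hydroxyl | O[C@@H]1[C@@H](c2c(OCc9ccccc9)cc(OCc9ccccc9)c3c2O[C@H](c2ccc(OCc9ccccc9)c(OCc9ccccc9)c2)[C@@H](OCc9ccccc9)C3)c2c(OCc9ccccc9)cc(OCc9ccccc9)c([C@H]3c4c(OCc9ccccc9)cc(OCc9ccccc9)cc4O[C@H](c4ccc(OCc9ccccc9)c(OCc9ccccc9)c4)[C@@H]3OC(=O)c3cc(OCc9ccccc9)c(OCc9ccccc9)c(OCc9ccccc9)c3)c2O[C@@H]1c1ccc(OCc9ccccc9)c(OCc9ccccc9)c1 | intermediate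
23 | nonadeca-O-benzyl target (top and middle 3-O-tri-O-benzylgallates, bottom 3-O-benzyl) | O=C(O[C@@H]1[C@@H](c2c(OCc9ccccc9)cc(OCc9ccccc9)c3c2O[C@H](c2ccc(OCc9ccccc9)c(OCc9ccccc9)c2)[C@@H](OCc9ccccc9)C3)c2c(OCc9ccccc9)cc(OCc9ccccc9)c([C@H]3c4c(OCc9ccccc9)cc(OCc9ccccc9)cc4O[C@H](c4ccc(OCc9ccccc9)c(OCc9ccccc9)c4)[C@@H]3OC(=O)c3cc(OCc9ccccc9)c(OCc9ccccc9)c(OCc9ccccc9)c3)c2O[C@@H]1c1ccc(OCc9ccccc9)c(OCc9ccccc9)c1)c1cc(OCc9ccccc9)c(OCc9ccccc9)c(OCc9ccccc9)c1 | intermediate
24 | CNP0269915.2, epicatechin 3-O-gallate-(4β→8)-epicatechin 3-O-gallate-(4β→8)-catechin | O=C(O[C@@H]1[C@@H](c2c(O)cc(O)c3c2O[C@H](c2ccc(O)c(O)c2)[C@@H](O)C3)c2c(O)cc(O)c([C@H]3c4c(O)cc(O)cc4O[C@H](c4ccc(O)c(O)c4)[C@@H]3OC(=O)c3cc(O)c(O)c(O)c3)c2O[C@@H]1c1ccc(O)c(O)c1)c1cc(O)c(O)c(O)c1 | target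

## Step count and risk

Total step count: 17.
Longest linear sequence: 11 steps, from 4 to 24 through steps 3, 4, 5, 6, 7, 10, 11, 14, 15, 16 and 17.

**Step 14 (key step, new method).**
- The addition may be too slow. The cation and quinone methide from 15 are stabilised by two trioxygenated rings and crowded at the methide carbon by four ortho substituents, while the double bond of 19 is only moderately nucleophilic. Self-condensation of 20 or its return to 15 would then take over.
- The cis relationship at C2/C3 may be lost, by bond rotation in the open benzylic cation or by participation of the gallate carbonyl before the ring closes.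
- Endo approach to the E isomer of 20, the usual preference of styrenes, would give the 3,4-cis isomer.
- Facial selectivity may be poor if catalyst and substrate are mismatched.

The fallback uses known chemistry and runs from 9 and 5 back to 21. Bromine–lithium exchange on 9 (n-BuLi, THF, −78 °C) and quenching with MeOH gives the bromine-free dimer F1. In parallel, 5 is esterified with 18 (DCC, DMAP) to tetra-O-benzylepicatechin 3-O-(tri-O-benzylgallate) F2. DDQ and 2-ethoxyethanol convert F2 into its 4-(2-ethoxyethoxy) derivative F3. TMSOTf-catalysed condensation of F3 with an excess of F1 in CH2Cl2 at −78 °C then forms the top C4–middle C8 bond by the cation chemistry of step 7, with the gallate carbonyl shielding one face, and gives 21.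

**Step 10.** The aryllithium 13 may be protonated before it adds, or may add sluggishly, because both partners are doubly ortho-substituted; benzylic deprotonation of a benzyl ether can then compete. The fallback runs from 9 to 15 and bypasses 12 and 14. Intermediate 13 is quenched with DMF, a far less hindered electrophile, to give the dimer C8-carbaldehyde F4. Commercial 3,5-bis(benzyloxy)phenol is converted with EtMgBr into bromomagnesium 3,5-bis(benzyloxy)phenoxide F5. Ortho-selective hydroxyalkylation of F5 with F4 in toluene/CH2Cl2, through a six-membered magnesium chelate, gives 15 directly.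

**Step 11.** The carbinol may be lost by ionisation during or after the deallylation, through the π-allylpalladium species or traces of acid on silica, which leads to premature quinone methide formation and self-condensation. The phenol may also be re-allylated. The fallback runs from 9 and 11 to 15. Aldehyde 11 is deprotonated with LiN(SiMe3)2 to lithium 3,5-bis(benzyloxy)-2-formylphenoxide F6. Intermediate 13, made from 9 as in step 10, is added to F6, and aqueous NH4Cl gives 15 without an allyl ether having to be removed.

**Step 13.** Markovnikov addition or incomplete Z selectivity may occur, and the Z-enol ester may isomerise on prolonged heating with the ruthenium catalyst. The fallback runs from 17 to 19. Rhodium-catalysed trans-hydroboration of 17 with pinacolborane ([RhCl(1,5-cyclooctadiene)]2, P(i-Pr)3, Et3N) gives the (Z)-alkenylboronate F7. KHF2 converts F7 into the potassium (Z)-alkenyltrifluoroborate F8. A Chan–Lam-type coupling of F8 with 18, mediated by Cu(OAc)2, then forms the vinyl C–O bond with retention of the double-bond geometry and gives 19.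

**Step 7.** Attack may occur through C6 of 3 or on the wrong face of the cation, and the silyl ether may be lost to the Lewis acid. The fallback runs from 6 to 9. Compound 6 is acetylated (Ac2O, pyridine) to the 3-O-acetate F9. DDQ and 2-ethoxyethanol give the 4-(2-ethoxyethoxy) acetate F10. TMSOTf-catalysed coupling of F10 with 3, now steered by acetoxonium participation, gives the dimer acetate F11. Methanolysis (K2CO3, MeOH/THF) gives the dimer alcohol F12, and TBSOTf with 2,6-lutidine returns 9.

## Further compounds

F1 | step 14 | bromine-free dimer, 3-O-TBS-5,7,3',4'-tetra-O-benzylepicatechin-(4β→8)-3,5,7,3',4'-penta-O-benzylcatechin | CC(C)(C)[Si](C)(C)O[C@@H]1[C@@H](c2c(OCc9ccccc9)cc(OCc9ccccc9)c3c2O[C@H](c2ccc(OCc9ccccc9)c(OCc9ccccc9)c2)[C@@H](OCc9ccccc9)C3)c2c(OCc9ccccc9)cc(OCc9ccccc9)cc2O[C@@H]1c1ccc(OCc9ccccc9)c(OCc9ccccc9)c1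
F2 | step 14 | 5,7,3',4'-tetra-O-benzylepicatechin 3-O-(3,4,5-tri-O-benzylgallate) | O=C(O[C@@H]1Cc2c(OCc9ccccc9)cc(OCc9ccccc9)cc2O[C@@H]1c1ccc(OCc9ccccc9)c(OCc9ccccc9)c1)c1cc(OCc9ccccc9)c(OCc9ccccc9)c(OCc9ccccc9)c1
F3 | step 14 | 4β-(2-ethoxyethoxy)-5,7,3',4'-tetra-O-benzylepicatechin 3-O-(3,4,5-tri-O-benzylgallate) | O=C(O[C@@H]1[C@@H](OCCOCC)c2c(OCc9ccccc9)cc(OCc9ccccc9)cc2O[C@@H]1c1ccc(OCc9ccccc9)c(OCc9ccccc9)c1)c1cc(OCc9ccccc9)c(OCc9ccccc9)c(OCc9ccccc9)c1
F4 | step 10 | dimer C8-carbaldehyde (9 with CHO in place of Br) | CC(C)(C)[Si](C)(C)O[C@@H]1[C@@H](c2c(OCc9ccccc9)cc(OCc9ccccc9)c3c2O[C@H](c2ccc(OCc9ccccc9)c(OCc9ccccc9)c2)[C@@H](OCc9ccccc9)C3)c2c(OCc9ccccc9)cc(OCc9ccccc9)c(C=O)c2O[C@@H]1c1ccc(OCc9ccccc9)c(OCc9ccccc9)c1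
F5 | step 10 | bromomagnesium 3,5-bis(benzyloxy)phenoxide | Br[Mg]Oc1cc(OCc9ccccc9)cc(OCc9ccccc9)c1
F6 | step 11 | lithium 3,5-bis(benzyloxy)-2-formylphenoxide | [Li+].[O-]c1cc(OCc9ccccc9)cc(OCc9ccccc9)c1C=O
F7 | step 13 | (Z)-2-{2-[3,4-bis(benzyloxy)phenyl]ethenyl}-4,4,5,5-tetramethyl-1,3,2-dioxaborolane | CC1(C)OB(/C=C\c2ccc(OCc9ccccc9)c(OCc9ccccc9)c2)OC1(C)C
F8 | step 13 | potassium (Z)-{2-[3,4-bis(benzyloxy)phenyl]ethenyl}trifluoroborate | [K+].F[B-](F)(F)/C=C\c1ccc(OCc9ccccc9)c(OCc9ccccc9)c1
F9 | step 7 | 3-O-acetyl-8-bromo-5,7,3',4'-tetra-O-benzyl-(−)-epicatechin | CC(=O)O[C@@H]1Cc2c(OCc9ccccc9)cc(OCc9ccccc9)c(Br)c2O[C@@H]1c1ccc(OCc9ccccc9)c(OCc9ccccc9)c1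
F10 | step 7 | 3-O-acetyl-8-bromo-4β-(2-ethoxyethoxy)-5,7,3',4'-tetra-O-benzyl-(−)-epicatechin | CC(=O)O[C@@H]1[C@@H](OCCOCC)c2c(OCc9ccccc9)cc(OCc9ccccc9)c(Br)c2O[C@@H]1c1ccc(OCc9ccccc9)c(OCc9ccccc9)c1
F11 | step 7 | bromo dimer 3-O-acetate (9 with acetyl in place of TBS) | CC(=O)O[C@@H]1[C@@H](c2c(OCc9ccccc9)cc(OCc9ccccc9)c3c2O[C@H](c2ccc(OCc9ccccc9)c(OCc9ccccc9)c2)[C@@H](OCc9ccccc9)C3)c2c(OCc9ccccc9)cc(OCc9ccccc9)c(Br)c2O[C@@H]1c1ccc(OCc9ccccc9)c(OCc9ccccc9)c1
F12 | step 7 | bromo dimer with free middle 3-hydroxyl | O[C@@H]1[C@@H](c2c(OCc9ccccc9)cc(OCc9ccccc9)c3c2O[C@H](c2ccc(OCc9ccccc9)c(OCc9ccccc9)c2)[C@@H](OCc9ccccc9)C3)c2c(OCc9ccccc9)cc(OCc9ccccc9)c(Br)c2O[C@@H]1c1ccc(OCc9ccccc9)c(OCc9ccccc9)c1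
A1 | alternative 1 | partly benzylated target with free catechols on the middle and bottom rings B and free bottom 3-hydroxyl | O=C(O[C@@H]1[C@@H](c2c(OCc9ccccc9)cc(OCc9ccccc9)c3c2O[C@H](c2ccc(O)c(O)c2)[C@@H](O)C3)c2c(OCc9ccccc9)cc(OCc9ccccc9)c([C@H]3c4c(OCc9ccccc9)cc(OCc9ccccc9)cc4O[C@H](c4ccc(OCc9ccccc9)c(OCc9ccccc9)c4)[C@@H]3OC(=O)c3cc(OCc9ccccc9)c(OCc9ccccc9)c(OCc9ccccc9)c3)c2O[C@@H]1c1ccc(O)c(O)c1)c1cc(OCc9ccccc9)c(OCc9ccccc9)c(OCc9ccccc9)c1
A2 | alternative 1 | bis-seco precursor of A1 with middle and bottom O1–C2 bonds open (C2 as CH2, C8a phenols free) | O=C(O[C@@H](Cc1ccc(O)c(O)c1)[C@@H](c2c(OCc9ccccc9)cc(OCc9ccccc9)c(C[C@H](O)Cc3ccc(O)c(O)c3)c2O)c2c(OCc9ccccc9)cc(OCc9ccccc9)c([C@H]3c4c(OCc9ccccc9)cc(OCc9ccccc9)cc4O[C@H](c4ccc(OCc9ccccc9)c(OCc9ccccc9)c4)[C@@H]3OC(=O)c3cc(OCc9ccccc9)c(OCc9ccccc9)c(OCc9ccccc9)c3)c2O)c1cc(OCc9ccccc9)c(OCc9ccccc9)c(OCc9ccccc9)c1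
A3 | alternative 2 | trimer precursor with complete middle ring A (free C8a hydroxyl, C7 triisopropylsilyl ether), open keto-phenol form | O=C(c1ccc(OCc9ccccc9)c(OCc9ccccc9)c1)[C@H](O[Si](C)(C)C(C)(C)C)[C@@H](c2c(OCc9ccccc9)cc(OCc9ccccc9)c3c2O[C@H](c2ccc(OCc9ccccc9)c(OCc9ccccc9)c2)[C@@H](OCc9ccccc9)C3)c2c(OCc9ccccc9)cc(O[Si](C(C)C)(C(C)C)C(C)C)c([C@H]3c4c(OCc9ccccc9)cc(OCc9ccccc9)cc4O[C@H](c4ccc(OCc9ccccc9)c(OCc9ccccc9)c4)[C@@H]3O[Si](C)(C)C(C)(C)C)c2O
A4 | alternative 2 | 4-substituted 3-(benzyloxy)cyclobut-2-enone carrying the bottom unit and the open middle C2–C4 chain (cyclobutenone C4 configuration not defined) | O=C(c1ccc(OCc9ccccc9)c(OCc9ccccc9)c1)[C@H](O[Si](C)(C)C(C)(C)C)[C@@H](c2c(OCc9ccccc9)cc(OCc9ccccc9)c3c2O[C@H](c2ccc(OCc9ccccc9)c(OCc9ccccc9)c2)[C@@H](OCc9ccccc9)C3)C1C(=O)C=C1OCc9ccccc9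
A5 | alternative 2 | top-unit siloxyalkyne, 4β-[(triisopropylsilyloxy)ethynyl]-3-O-TBS-5,7,3',4'-tetra-O-benzylepicatechin | CC(C)[Si](C(C)C)(C(C)C)OC#C[C@H]1c2c(OCc9ccccc9)cc(OCc9ccccc9)cc2O[C@H](c2ccc(OCc9ccccc9)c(OCc9ccccc9)c2)[C@@H]1O[Si](C)(C)C(C)(C)C
A6 | alternative 3 | perbenzylated target with bottom 3-O-benzyl (identical with 23) | O=C(O[C@@H]1[C@@H](c2c(OCc9ccccc9)cc(OCc9ccccc9)c3c2O[C@H](c2ccc(OCc9ccccc9)c(OCc9ccccc9)c2)[C@@H](OCc9ccccc9)C3)c2c(OCc9ccccc9)cc(OCc9ccccc9)c([C@H]3c4c(OCc9ccccc9)cc(OCc9ccccc9)cc4O[C@H](c4ccc(OCc9ccccc9)c(OCc9ccccc9)c4)[C@@H]3OC(=O)c3cc(OCc9ccccc9)c(OCc9ccccc9)c(OCc9ccccc9)c3)c2O[C@@H]1c1ccc(OCc9ccccc9)c(OCc9ccccc9)c1)c1cc(OCc9ccccc9)c(OCc9ccccc9)c(OCc9ccccc9)c1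
A7 | alternative 3 | seco carbinol with middle C4–C4a open (C2 aryl ether, C3 gallate, C4 carbinol on the bottom unit; C4 configuration not defined) | O=C(O[C@H](C(O)c2c(OCc9ccccc9)cc(OCc9ccccc9)c3c2O[C@H](c2ccc(OCc9ccccc9)c(OCc9ccccc9)c2)[C@@H](OCc9ccccc9)C3)[C@@H](c1ccc(OCc9ccccc9)c(OCc9ccccc9)c1)Oc1cc(OCc9ccccc9)cc(OCc9ccccc9)c1[C@H]2c3c(OCc9ccccc9)cc(OCc9ccccc9)cc3O[C@H](c3ccc(OCc9ccccc9)c(OCc9ccccc9)c3)[C@@H]2OC(=O)c2cc(OCc9ccccc9)c(OCc9ccccc9)c(OCc9ccccc9)c2)c1cc(OCc9ccccc9)c(OCc9ccccc9)c(OCc9ccccc9)c1
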